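## Retrosynthetic overview

- The target should come from global hydrogenolysis of a perbenzylated, doubly C8-bromo-capped trimer digallate, made by double galloylation of the two free 3-OH groups; the C4(middle)–C6(bottom) bond comes from a flavan-4-yl cation and C8-bromo-capped catechin.
- Ring C of the middle unit is disconnected by a [3+3] annulation of a free phenol with a cis-2,3-epoxy-3-arylpropanal: C4a–C4 by ortho-hydroxyalkylation and O1–C2 by 6-endo epoxide opening, in one titanium-templated operation.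
- Enabling feature: ring A of the middle unit is a phloroglucinol ring whose O1 (on C8a) lies between C8, already carrying C4 of the upper unit, and C4a, its only free ortho carbon, so the phenol is a 1,3-C,O-bis-nucleophile. C2–C3–C4 of ring C is an epoxy aldehyde whose C2 is benzylic to catechol ring B and whose C4 oxygen is the later leaving group.
- The phenol comes from an epicatechin-derived 4β-alkoxy electrophile and 3,5-bis(benzyloxy)phenol; the epoxide comes from Jacobsen epoxidation of a (Z)-cinnamate, the only stereo-element made by catalysis, relayed to C2 (inversion) and then to C4 (anti attack).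
- Ring order: the rings of the upper and bottom units are bought ((−)-epicatechin, (+)-catechin); ring C of the middle unit is the only ring built.

Key step: step 12

Remark: the carbinol carbon C4 of the middle unit formed in the key step is expected as an epimer mixture and is written without configuration; the following step ionises it, so its configuration does not reach the target.

## Route

Step 1
Reactants: 1 (−)-epicatechin
Product: 2 5,7,3',4'-tetra-O-benzyl-(−)-epicatechin
Conditions: BnBr (4.4 equiv), K2CO3, DMF, 0 °C → rt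
Reagents that add atoms: benzyl bromide, BrCc1ccccc1
Why: Williamson etherification of the four phenols, the secondary 3-OH not being deprotonated by K2CO3; no stereocenter is touched.

Step 2
Reactants: 2 5,7,3',4'-tetra-O-benzyl-(−)-epicatechin
Product: 3 8-bromo-5,7,3',4'-tetra-O-benzyl-(−)-epicatechin
Conditions: NBS (1.0 equiv), CH2Cl2, −40 → 0 °C
Reagents that add atoms: N-bromosuccinimide, BrN1C(=O)CCC1=O
Why: Electrophilic aromatic bromination of ring A should go to C8 (flanked by O1 and one OBn) rather than C6 (between two OBn); the bromine later blocks self-condensation through C8.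

Step 3
Reactants: 3 8-bromo-5,7,3',4'-tetra-O-benzyl-(−)-epicatechin
Product: 4 8-bromo-4β-(2-ethoxyethoxy)-5,7,3',4'-tetra-O-benzyl-(−)-epicatechin (2,3-cis-3,4-trans)
Conditions: DDQ (2 equiv), 2-ethoxyethanol (5 equiv), CH2Cl2, rt
Reagents that add atoms: 2-ethoxyethanol, CCOCCO
Why: DDQ benzylic oxidation (hydride abstraction at C4 to the ring-A-stabilised cation) and capture by the alcohol anti to the 3-OH should give the 3,4-trans (4β) ether.

Step 4
Reactants: 4 8-bromo-4β-(2-ethoxyethoxy)-5,7,3',4'-tetra-O-benzyl-(−)-epicatechin; 5 3,5-bis(benzyloxy)phenol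
Product: 6 8-bromo-4β-[2-hydroxy-4,6-bis(benzyloxy)phenyl]-5,7,3',4'-tetra-O-benzyl-(−)-epicatechin (3,4-trans)
Conditions: 5 (4 equiv), Me3SiOTf (0.2 equiv), CH2Cl2, −78 → −40 °C; Et3N quench
Reagents that add atoms: none
Why: Friedel–Crafts alkylation via the flavan-4-yl cation: the phenol should attack anti to the 3-OH (4β) through its C2, the ring carbon flanked by OH and one OBn and less hindered than the carbon between two OBn (the bias that sends benzylated flavan nucleophiles to C8, not C6), while the excess of 5 suppresses double alkylation.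

Step 5
Reactants: 7 3,4-bis(benzyloxy)benzaldehyde; 8 methyl 2-[bis(2,2,2-trifluoroethoxy)phosphoryl]acetate
Product: 9 methyl (Z)-3-[3,4-bis(benzyloxy)phenyl]prop-2-enoate
Conditions: KN(SiMe3)2, 18-crown-6, THF, −78 °C
Reagents that add atoms: none
Why: Still–Gennari variant of the Horner–Wadsworth–Emmons olefination, in which fast elimination from the trifluoroethyl phosphonate adduct should deliver the (Z)-alkene.

Step 6
Reactants: 9 methyl (Z)-3-[3,4-bis(benzyloxy)phenyl]prop-2-enoate
Product: 10 methyl (2S,3S)-3-[3,4-bis(benzyloxy)phenyl]oxirane-2-carboxylate (cis-epoxide)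
Conditions: (S,S)-(salen)MnCl [(S,S)-N,N'-bis(3,5-di-tert-butylsalicylidene)-1,2-cyclohexanediaminomanganese chloride, 5 mol %], NaOCl (aq, pH 11.3), 4-phenylpyridine N-oxide, CH2Cl2, 0 °C
Reagents that add atoms: sodium hypochlorite, [Na+].[O-]Cl
Why: Jacobsen–Katsuki epoxidation of a cis-disubstituted aryl alkene, where side-on approach to the oxo-manganese salen species should set both epoxide carbons as (2S,3S), by analogy with the (R,R)-complex giving (2R,3R)-glycidates from cis-cinnamates.

Step 7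
Reactants: 10 methyl (2S,3S)-3-[3,4-bis(benzyloxy)phenyl]oxirane-2-carboxylate
Product: 11 [(2R,3S)-3-[3,4-bis(benzyloxy)phenyl]oxiran-2-yl]methanol (cis-epoxide)
Conditions: NaBH4, MeOH/THF, 0 °C
Reagents that add atoms: none
Why: Hydride reduction of the α-alkoxy-activated ester should leave the epoxide and both stereocenters untouched (the C2 descriptor changes to R only through the priority rules).

Step 8
Reactants: 11 [(2R,3S)-3-[3,4-bis(benzyloxy)phenyl]oxiran-2-yl]methanol
Product: 12 (2S,3S)-3-[3,4-bis(benzyloxy)phenyl]oxirane-2-carbaldehyde (cis-epoxide)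
Conditions: Dess–Martin periodinane, pyridine, CH2Cl2, 0 °C; used at once without chromatography
Reagents that add atoms: none
Why: Dess–Martin oxidation under buffered, non-basic conditions should give the α,β-epoxy aldehyde without epimerising the α-carbon.

Step 9
Reactants: 13 (+)-catechin
Product: 14 5,7,3',4'-tetra-O-benzyl-(+)-catechin
Conditions: BnBr (4.4 equiv), K2CO3, DMF, 0 °C → rt
Reagents that add atoms: benzyl bromide, BrCc1ccccc1
Why: Williamson etherification of the four phenols; no stereocenter is touched.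

Step 10
Reactants: 14 5,7,3',4'-tetra-O-benzyl-(+)-catechin
Product: 15 3,5,7,3',4'-penta-O-benzyl-(+)-catechin
Conditions: NaH, BnBr, DMF, 0 °C → rt
Reagents that add atoms: benzyl bromide, BrCc1ccccc1
Why: Williamson etherification of the secondary alkoxide, which keeps the bottom 3-OH masked during the later galloylation.

Step 11
Reactants: 15 3,5,7,3',4'-penta-O-benzyl-(+)-catechin
Product: 16 8-bromo-3,5,7,3',4'-penta-O-benzyl-(+)-catechin
Conditions: NBS (1.0 equiv), CH2Cl2, −78 → 0 °C
Reagents that add atoms: N-bromosuccinimide, BrN1C(=O)CCC1=O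
Why: Electrophilic aromatic bromination at C8 should leave C6 as the only free ring position of this nucleophile.

Step 12
Reactants: 6 8-bromo-4β-[2-hydroxy-4,6-bis(benzyloxy)phenyl]-5,7,3',4'-tetra-O-benzyl-(−)-epicatechin; 12 (2S,3S)-3-[3,4-bis(benzyloxy)phenyl]oxirane-2-carbaldehyde
Product: 19 8-bromo-5,7,3',4'-tetra-O-benzylepicatechin-(4β→8)-[5,7,3',4'-tetra-O-benzyl-(2R,3R)-2,3-cis-flavan-3,4-diol] (C4 carbinol epimers), via aryloxytitanium triisopropoxide 17 (not isolated), via epoxy carbinol adduct 18 (not isolated)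
Conditions: Ti(OiPr)4 (1.2 equiv), toluene, rt, then evaporation of iPrOH; 12 (1.3 equiv), CH2Cl2, 4 Å MS, −20 °C → rt; aqueous tartaric acid work-up
Reagents that add atoms: none
Why: Proposed new method: the aryloxytitanium 17 binds the aldehyde of 12 and delivers C4a, the only free carbon ortho to the titanium-bound oxygen, to the carbonyl carbon through a six-membered chelate (C4a–C4 bond), after which the rearomatised phenoxide opens the epoxide of the titanium-bound 2,3-epoxy alkoxide 18 at its distal benzylic carbon (O1–C2 bond). The closest known reaction types are the ortho-specific hydroxyalkylation of magnesium and titanium phenoxides with aldehydes, the Ti(OiPr)4-mediated opening of 2,3-epoxy alcohols at the carbon remote from the carbinol, and the acid-mediated cyclisation of 2-(3-aryl-2,3-epoxypropyl)phenols to flavan-3-ols; running them as one cascade on an epoxy aldehyde is what is new. Ring C closes in the 6-endo-tet mode, preferred over 5-exo because C2 is benzylic to the dialkoxyphenyl ring and the titanium alkoxide activates the epoxide oxygen. C3 keeps its epoxide C–O bond (3R), C2 is formed with inversion at the (3S) carbon of the cis-epoxide (2R, hence 2,3-cis), and the C4 carbinol is uncontrolled and irrelevant because step 13 ionises it. The step needs ortho regioselectivity, which the chelate and the occupied C8 position secure, and backside (inverting) opening rather than ionisation at C2, which intramolecular delivery in a non-polar medium at low temperature should favour.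

Step 13
Reactants: 19 8-bromo-5,7,3',4'-tetra-O-benzylepicatechin-(4β→8)-[5,7,3',4'-tetra-O-benzyl-(2R,3R)-2,3-cis-flavan-3,4-diol]; 16 8-bromo-3,5,7,3',4'-penta-O-benzyl-(+)-catechin
Product: 20 8-bromo-5,7,3',4'-tetra-O-benzylepicatechin-(4β→8)-5,7,3',4'-tetra-O-benzylepicatechin-(4β→6)-8-bromo-3,5,7,3',4'-penta-O-benzylcatechin (both upper 3-OH groups free)
Conditions: 16 (3 equiv), Me3SiOTf (0.3 equiv), 4 Å MS, CH2Cl2, −78 → −30 °C; Et3N quench
Reagents that add atoms: none
Why: Friedel–Crafts alkylation through the flavan-4-yl cation of 19 (both C4 epimers converge): C6 of 16, its only free ring carbon, should attack anti to the axial 3-OH of the 2,3-cis middle unit, setting C4 as 3,4-trans (4β), while the C8 bromine of the upper unit prevents self-condensation.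

Step 14
Reactants: 20 protected trimer diol; 21 3,4,5-tris(benzyloxy)benzoic acid
Product: 22 3,3''-bis-O-[3,4,5-tris(benzyloxy)benzoyl] derivative of 20 (upper and middle 3-O-gallate, fully benzylated, two C8 bromines)
Conditions: 21 (6 equiv), DCC, DMAP, CH2Cl2, rt, 48 h
Reagents that add atoms: none
Why: Steglich esterification should acylate the two free secondary 3-OH groups, the bottom 3-OH being masked as its benzyl ether.

Step 15
Reactants: 22 perbenzylated dibromo trimer digallate
Product: 23 (−)-epicatechin-3-O-gallate-(4β→8)-(−)-epicatechin-3-O-gallate-(4β→6)-(+)-catechin (CNP0154615.1)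
Conditions: H2 (1 atm), Pd(OH)2/C, THF/MeOH/H2O, rt
Reagents that add atoms: none
Why: Catalytic hydrogenolysis should cleave all nineteen benzyl ethers and both aryl C–Br bonds while the gallate esters, the interflavan bonds and all stereocenters are kept.

## Compound list

1 | (−)-epicatechin | O[C@@H]1Cc2c(O)cc(O)cc2O[C@@H]1c1ccc(O)c(O)c1 | starting material
2 | 5,7,3',4'-tetra-O-benzyl-(−)-epicatechin | O[C@@H]1Cc2c(OCc3ccccc3)cc(OCc3ccccc3)cc2O[C@@H]1c1ccc(OCc2ccccc2)c(OCc2ccccc2)c1 | intermediate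
3 | 8-bromo-5,7,3',4'-tetra-O-benzyl-(−)-epicatechin | O[C@@H]1Cc2c(OCc3ccccc3)cc(OCc3ccccc3)c(Br)c2O[C@@H]1c1ccc(OCc2ccccc2)c(OCc2ccccc2)c1 | intermediate
4 | 8-bromo-4β-(2-ethoxyethoxy)-5,7,3',4'-tetra-O-benzyl-(−)-epicatechin | O[C@@H]1[C@@H](OCCOCC)c2c(OCc3ccccc3)cc(OCc3ccccc3)c(Br)c2O[C@@H]1c1ccc(OCc2ccccc2)c(OCc2ccccc2)c1 | intermediate
5 | 3,5-bis(benzyloxy)phenol | Oc1cc(OCc2ccccc2)cc(OCc2ccccc2)c1 | starting material
6 | 8-bromo-4β-[2-hydroxy-4,6-bis(benzyloxy)phenyl]-5,7,3',4'-tetra-O-benzyl-(−)-epicatechin | O[C@@H]1[C@@H](c2c(O)cc(OCc3ccccc3)cc2OCc2ccccc2)c2c(OCc3ccccc3)cc(OCc3ccccc3)c(Br)c2O[C@@H]1c1ccc(OCc2ccccc2)c(OCc2ccccc2)c1 | intermediate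
7 | 3,4-bis(benzyloxy)benzaldehyde | O=Cc1ccc(OCc2ccccc2)c(OCc2ccccc2)c1 | starting material
8 | methyl 2-[bis(2,2,2-trifluoroethoxy)phosphoryl]acetate | COC(=O)CP(=O)(OCC(F)(F)F)OCC(F)(F)F | starting material
9 | methyl (Z)-3-[3,4-bis(benzyloxy)phenyl]prop-2-enoate | COC(=O)/C=C\c1ccc(OCc2ccccc2)c(OCc2ccccc2)c1 | intermediate
10 | methyl (2S,3S)-3-[3,4-bis(benzyloxy)phenyl]oxirane-2-carboxylate (cis) | COC(=O)[C@H]1O[C@H]1c1ccc(OCc2ccccc2)c(OCc2ccccc2)c1 | intermediate
11 | [(2R,3S)-3-[3,4-bis(benzyloxy)phenyl]oxiran-2-yl]methanol (cis) | OC[C@H]1O[C@H]1c1ccc(OCc2ccccc2)c(OCc2ccccc2)c1 | intermediate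
12 | (2S,3S)-3-[3,4-bis(benzyloxy)phenyl]oxirane-2-carbaldehyde (cis) | O=C[C@H]1O[C@H]1c1ccc(OCc2ccccc2)c(OCc2ccccc2)c1 | intermediate
13 | (+)-catechin | O[C@H]1Cc2c(O)cc(O)cc2O[C@@H]1c1ccc(O)c(O)c1 | starting material
14 | 5,7,3',4'-tetra-O-benzyl-(+)-catechin | O[C@H]1Cc2c(OCc3ccccc3)cc(OCc3ccccc3)cc2O[C@@H]1c1ccc(OCc2ccccc2)c(OCc2ccccc2)c1 | intermediate
15 | 3,5,7,3',4'-penta-O-benzyl-(+)-catechin | C(c1ccccc1)O[C@H]1Cc2c(OCc3ccccc3)cc(OCc3ccccc3)cc2O[C@@H]1c1ccc(OCc2ccccc2)c(OCc2ccccc2)c1 | intermediate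
16 | 8-bromo-3,5,7,3',4'-penta-O-benzyl-(+)-catechin | C(c1ccccc1)O[C@H]1Cc2c(OCc3ccccc3)cc(OCc3ccccc3)c(Br)c2O[C@@H]1c1ccc(OCc2ccccc2)c(OCc2ccccc2)c1 | intermediate
17 | aryloxytitanium triisopropoxide of 6 (not isolated) | O[C@@H]1[C@@H](c2c(O[Ti](OC(C)C)(OC(C)C)OC(C)C)cc(OCc3ccccc3)cc2OCc2ccccc2)c2c(OCc3ccccc3)cc(OCc3ccccc3)c(Br)c2O[C@@H]1c1ccc(OCc2ccccc2)c(OCc2ccccc2)c1 | intermediate
18 | epoxy carbinol adduct: 6 carrying at the free ortho carbon a CH(OH) group bonded to the intact cis-epoxide, titanium-bound in the flask and drawn protonated, carbinol epimers (not isolated) | O[C@@H]1[C@@H](c2c(O)c(C(O)[C@H]3O[C@H]3c3ccc(OCc4ccccc4)c(OCc4ccccc4)c3)c(OCc3ccccc3)cc2OCc2ccccc2)c2c(OCc3ccccc3)cc(OCc3ccccc3)c(Br)c2O[C@@H]1c1ccc(OCc2ccccc2)c(OCc2ccccc2)c1 | intermediate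
19 | 8-bromo-5,7,3',4'-tetra-O-benzylepicatechin-(4β→8)-[5,7,3',4'-tetra-O-benzyl-(2R,3R)-2,3-cis-flavan-3,4-diol], C4 carbinol epimers | O[C@@H]1[C@@H](c2c(OCc3ccccc3)cc(OCc3ccccc3)c3c2O[C@H](c2ccc(OCc4ccccc4)c(OCc4ccccc4)c2)[C@H](O)C3O)c2c(OCc3ccccc3)cc(OCc3ccccc3)c(Br)c2O[C@@H]1c1ccc(OCc2ccccc2)c(OCc2ccccc2)c1 | intermediate
20 | 8-bromo-tetra-O-benzylepicatechin-(4β→8)-tetra-O-benzylepicatechin-(4β→6)-8-bromo-penta-O-benzylcatechin | O[C@@H]1[C@@H](c2c(OCc3ccccc3)cc(OCc3ccccc3)c3c2O[C@H](c2ccc(OCc4ccccc4)c(OCc4ccccc4)c2)[C@H](O)[C@H]3c2c(OCc3ccccc3)c(Br)c3c(c2OCc2ccccc2)C[C@H](OCc2ccccc2)[C@@H](c2ccc(OCc4ccccc4)c(OCc4ccccc4)c2)O3)c2c(OCc3ccccc3)cc(OCc3ccccc3)c(Br)c2O[C@@H]1c1ccc(OCc2ccccc2)c(OCc2ccccc2)c1 | intermediate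
21 | 3,4,5-tris(benzyloxy)benzoic acid | OC(=O)c1cc(OCc2ccccc2)c(OCc2ccccc2)c(OCc2ccccc2)c1 | starting material
22 | 3,3''-bis-O-[3,4,5-tris(benzyloxy)benzoyl] derivative of 20 | O=C(O[C@@H]1[C@@H](c2c(OCc3ccccc3)cc(OCc3ccccc3)c3c2O[C@H](c2ccc(OCc4ccccc4)c(OCc4ccccc4)c2)[C@H](OC(=O)c2cc(OCc4ccccc4)c(OCc4ccccc4)c(OCc4ccccc4)c2)[C@H]3c2c(OCc3ccccc3)c(Br)c3c(c2OCc2ccccc2)C[C@H](OCc2ccccc2)[C@@H](c2ccc(OCc4ccccc4)c(OCc4ccccc4)c2)O3)c2c(OCc3ccccc3)cc(OCc3ccccc3)c(Br)c2O[C@@H]1c1ccc(OCc2ccccc2)c(OCc2ccccc2)c1)c1cc(OCc2ccccc2)c(OCc2ccccc2)c(OCc2ccccc2)c1 | intermediate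
23 | (−)-epicatechin-3-O-gallate-(4β→8)-(−)-epicatechin-3-O-gallate-(4β→6)-(+)-catechin | O=C(O[C@@H]1[C@@H](c2c(O)cc(O)c3c2O[C@H](c2ccc(O)c(O)c2)[C@H](OC(=O)c2cc(O)c(O)c(O)c2)[C@H]3c2c(O)cc3c(c2O)C[C@H](O)[C@@H](c2ccc(O)c(O)c2)O3)c2c(O)cc(O)cc2O[C@@H]1c1ccc(O)c(O)c1)c1cc(O)c(O)c(O)c1 | target

## Summary and risks

Total step count: 15. Longest linear sequence: 8 steps (steps 5, 6, 7, 8, 12, 13, 14, 15; the branch through steps 1–4 is equally long).

Steps most likely to fail:

1. Step 12 (proposed new method). The epoxide may ionise at the electron-rich benzylic carbon before or instead of backside attack, which would erode the 2,3-cis stereochemistry or cause rearrangement to a carbonyl compound. The ortho-hydroxybenzyl titanate may also condense with a second phenol, and titanium isopropoxide may reduce the aldehyde. Fallback (known chemistry): ring C of the middle unit is bought instead of built. It sets out from 2 and 4: Me3SiOTf-catalysed Friedel–Crafts coupling of the cation of 4 with an excess of 2 (attack through C8 of 2, anti to the 3-OH) should give the dimer 8-bromo-5,7,3',4'-tetra-O-benzylepicatechin-(4β→8)-5,7,3',4'-tetra-O-benzylepicatechin F1. DDQ oxidation of F1 at C4 of the lower unit in wet CH2Cl2 should then give 19 as its 4β-hydroxy epimer, where the route is rejoined.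

2. Step 4. The flavan-4-yl cation may attack the phenol at the carbon between the two benzyloxy groups (para to OH) as well as at the ortho carbon, and the product may be alkylated a second time; the para isomer cannot undergo the annulation. Fallback: the assembly order is reversed so that no free phenol nucleophile is needed. It sets out from 2: DDQ and 2-ethoxyethanol should give the uncapped electrophile 4β-(2-ethoxyethoxy)-5,7,3',4'-tetra-O-benzyl-(−)-epicatechin F2. Me3SiOTf coupling of F2 with an excess of 16 (C6 is its only free position) should give 5,7,3',4'-tetra-O-benzylepicatechin-(4β→6)-8-bromo-3,5,7,3',4'-penta-O-benzylcatechin F3. A second Me3SiOTf coupling of F3 (through C8 of its epicatechin unit, the most reactive free position) with the bromo-capped electrophile 4 should give 20, where the route is rejoined.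

3. Step 6. The radical intermediate of the manganese-salen epoxidation is stabilised by the dialkoxyphenyl ring, so partial cis-to-trans isomerisation is possible; ring chlorination by hypochlorite and incomplete enantioselectivity are further concerns. Fallback: oxygen transfer is switched to a hydroxyl-directed, stereospecific epoxidation. It sets out from 9: i-Bu2AlH reduction (CH2Cl2, −78 °C) should give (Z)-3-[3,4-bis(benzyloxy)phenyl]prop-2-en-1-ol F4. Sharpless asymmetric epoxidation of F4 (Ti(OiPr)4, D-(−)-diethyl tartrate, t-BuOOH, 4 Å MS, CH2Cl2, −20 °C) should give 11 directly, where the route is rejoined.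

Further compounds

F1 | step 12 | 8-bromo-5,7,3',4'-tetra-O-benzylepicatechin-(4β→8)-5,7,3',4'-tetra-O-benzylepicatechin | O[C@@H]1[C@@H](c2c(OCc3ccccc3)cc(OCc3ccccc3)c3c2O[C@H](c2ccc(OCc4ccccc4)c(OCc4ccccc4)c2)[C@H](O)C3)c2c(OCc3ccccc3)cc(OCc3ccccc3)c(Br)c2O[C@@H]1c1ccc(OCc2ccccc2)c(OCc2ccccc2)c1
F2 | step 4 | 4β-(2-ethoxyethoxy)-5,7,3',4'-tetra-O-benzyl-(−)-epicatechin | O[C@@H]1[C@@H](OCCOCC)c2c(OCc3ccccc3)cc(OCc3ccccc3)cc2O[C@@H]1c1ccc(OCc2ccccc2)c(OCc2ccccc2)c1
F3 | step 4 | 5,7,3',4'-tetra-O-benzylepicatechin-(4β→6)-8-bromo-3,5,7,3',4'-penta-O-benzylcatechin | O[C@@H]1[C@@H](c2c(OCc3ccccc3)c(Br)c3c(c2OCc2ccccc2)C[C@H](OCc2ccccc2)[C@@H](c2ccc(OCc4ccccc4)c(OCc4ccccc4)c2)O3)c2c(OCc3ccccc3)cc(OCc3ccccc3)cc2O[C@@H]1c1ccc(OCc2ccccc2)c(OCc2ccccc2)c1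
F4 | step 6 | (Z)-3-[3,4-bis(benzyloxy)phenyl]prop-2-en-1-ol | OC/C=C\c1ccc(OCc2ccccc2)c(OCc2ccccc2)c1
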